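## Retrosynthetic overview

1. The strategy rests on ring B (C3a, C4, C5, C6, C7, C7a). It carries O1 on C7a, OMe on C7, H on C6, a carbon substituent on C5, H on C4 and the chain carbon C3 on C3a. A 3-alkoxy-4-methoxypyridazine with a carbonyl group on C6 leaves exactly this pattern when it exchanges N2 for an alkyne hung on its oxygen through C2–C3.
2. Last cuts: two O-benzyl groups and one silyl group. Then the furofuran (rings D and E, primed locants) is cut at C3a'–C6a' and O5'–C4' to a ring-B cinnamyl bromide and a syringyl epoxy alcohol (titanocene radical cascade).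
3. Key cut: C3a–C7a and C4–C5. This opens rings B and C together to the pyridazinyl ether of a syn homopropargylic alcohol.
4. That ether comes from O-benzylvanillin, a chiral allenylstannane (from (R)-glyceraldehyde acetonide) and a chloropyridazine ester (from 3,6-dichloro-4-methoxypyridazine).
5. Ring order: A and F are bought; B and C form together; then D and E form one after the other in one flask.

Key step: step 8

**Remark on the structure.** The SMILES is read as the cis (2S,3S) dihydrobenzofuran and the exo,exo (1'S,3a'R,4'S,6a'R) furofuran. Ring A is the guaiacyl ring on C2, ring C the dihydrofuran ring, ring D the tetrahydrofuran ring that carries the syringyl ring F on C1', and ring E the one that carries ring B on C4'.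

**Remark on protection.** The C3 hydroxymethyl group is carried as its triisopropylsilyl ether. A smaller silyl group could migrate to the 1,3-related alkoxide of step 7.

## Route

Step 1
Reactants: 1 (R)-2,2-dimethyl-1,3-dioxolane-4-carbaldehyde
Product: 3 (S)-but-3-yne-1,2-diol, via ethynyldioxolane 2 (not isolated)
Conditions: dimethyl (1-diazo-2-oxopropyl)phosphonate, K2CO3, MeOH, 0 °C to rt; then 2 M aq. HCl, rt
Reagents that add atoms: dimethyl (1-diazo-2-oxopropyl)phosphonate CC(=O)C(=[N+]=[N-])P(=O)(OC)OC
Why: Ohira–Bestmann (Seyferth–Gilbert) homologation turns CHO into C≡CH without touching the adjacent C–O stereocentre, and acid hydrolysis of the acetonide in the same flask avoids handling the volatile alkyne.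

Step 2
Reactants: 3 (S)-but-3-yne-1,2-diol
Product: 4 (S)-1-[(triisopropylsilyl)oxy]but-3-yn-2-ol
Conditions: iPr3SiCl, imidazole, CH2Cl2, 0 °C
Reagents that add atoms: chlorotriisopropylsilane CC(C)[Si](Cl)(C(C)C)C(C)C
Why: Sterically controlled silylation, in which the bulky chlorosilane should take the primary hydroxyl and leave the propargylic secondary one free.

Step 3
Reactants: 4 (S)-1-[(triisopropylsilyl)oxy]but-3-yn-2-ol
Product: 5 (S)-1-[(triisopropylsilyl)oxy]but-3-yn-2-yl methanesulfonate
Conditions: MsCl, Et3N, CH2Cl2, −78 to 0 °C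
Reagents that add atoms: methanesulfonyl chloride CS(=O)(=O)Cl
Why: O-sulfonylation leaves the C–O bond intact, so the S centre is kept and gains the leaving group for the SN2' step.

Step 4
Reactants: 5 (S)-1-[(triisopropylsilyl)oxy]but-3-yn-2-yl methanesulfonate
Product: 6 (P)-tributyl{4-[(triisopropylsilyl)oxy]buta-1,2-dien-1-yl}stannane (axis aS)
Conditions: Bu3SnH, LiN(iPr)2, THF, 0 °C; CuBr·SMe2, −78 °C; then 5, −78 °C
Reagents that add atoms: tributyltin hydride CCCC[SnH](CCCC)CCCC
Why: SN2' displacement of a propargylic mesylate by a stannylcopper reagent is known to run anti, so the S centre should be relayed into the P axis of the allene.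

Step 5
Reactants: 6 (P)-allenylstannane; 7 4-(benzyloxy)-3-methoxybenzaldehyde (O-benzylvanillin)
Product: 8 (1S,2S)-1-[4-(benzyloxy)-3-methoxyphenyl]-2-{[(triisopropylsilyl)oxy]methyl}but-3-yn-1-ol (syn)
Conditions: BF3·OEt2, CH2Cl2, −78 °C
Reagents that add atoms: none
Why: Lewis acid promoted SE2' addition of a chiral allenylstannane, in which the BF3-bound aldehyde should attack the CH2OSi-bearing allene carbon anti to tin (future C3 set as S) and the open transition state that keeps the aryl group away from CH2OSi should favour the syn adduct (future C2 set as S).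

Step 6
Reactants: 9 3,6-dichloro-4-methoxypyridazine
Product: 10 methyl 6-chloro-5-methoxypyridazine-3-carboxylate
Conditions: CO (5 bar), Pd(dppf)Cl2 (cat.), Et3N, MeOH, 60 °C
Reagents that add atoms: carbon monoxide [C-]#[O+]; methanol CO
Why: Palladium-catalysed methoxycarbonylation, in which zerovalent palladium should insert first into the C6–Cl bond (unhindered, meta to the donor OMe) and leave the C3–Cl bond next to OMe for step 7.

Step 7
Reactants: 8 syn alcohol; 10 methyl 6-chloro-5-methoxypyridazine-3-carboxylate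
Product: 11 methyl 6-{[(1S,2S)-1-[4-(benzyloxy)-3-methoxyphenyl]-2-{[(triisopropylsilyl)oxy]methyl}but-3-yn-1-yl]oxy}-5-methoxypyridazine-3-carboxylate
Conditions: NaH added last to 8 + 10, THF, 0 °C
Reagents that add atoms: none
Why: SNAr (addition–elimination) at the only C–Cl carbon, activated by the ring nitrogens and the para ester; the carbinol C–O bond is untouched, so both stereocentres are retained, and the bulky silyl group should not migrate.

Step 8
Reactants: 11 pyridazinyl ether
Product: 13 methyl (2S,3S)-2-[4-(benzyloxy)-3-methoxyphenyl]-7-methoxy-3-{[(triisopropylsilyl)oxy]methyl}-2,3-dihydro-1-benzofuran-5-carboxylate, via bridged diazabicyclooctatriene adduct 12 (not isolated)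
Conditions: 1,3,5-triisopropylbenzene (dilute, degassed), BHT (cat.), base-washed sealed tube, 200–230 °C
Reagents that add atoms: none
Why: Heating folds the terminal alkyne (two-electron partner) over the ester-activated pyridazine (four-electron partner) for an intramolecular inverse-electron-demand [4+2] addition across the two ring carbons next to nitrogen, which makes C3a–C7a and C4–C5 in adduct 12, and 12 at once loses N2 by retro-[4+2] to leave ring B aromatic. The closest known reaction type is the thermal intramolecular alkyne–1,2-diazine Diels–Alder reaction that converts 3-(but-3-ynyloxy)- and 3-(but-3-ynylamino)pyridazines into dihydrobenzofurans and indolines. Ring C (O1, C2, C3, C3a, C7a) closes five-membered because the three-atom tether O1–C2–C3 ties the diene terminus to the inner alkyne carbon, and ring B closes by the cycloaddition–cycloreversion itself from four pyridazine carbons and both alkyne carbons. No lasting stereocentre is made, since the two bridgehead centres of 12 vanish with N2 and no bond to C2 or C3 is broken, so the syn pair of 11 should become the cis (2S,3S) pair of 13. The tether fixes the regiochemistry (OMe on C7, H on C6, ester on C5, H on C4), so the selectivity needed is chemoselectivity for cycloaddition over retro-ene or ionic loss of the benzylic pyridazinyl ether. The ester lowers the diazine LUMO against the two alkoxy donors, the two tether substituents favour the folded rotamer, and a dilute, apolar, acid-free medium disfavours ionisation.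

Step 9
Reactants: 13 cis ester
Product: 14 {(2S,3S)-2-[4-(benzyloxy)-3-methoxyphenyl]-7-methoxy-3-{[(triisopropylsilyl)oxy]methyl}-2,3-dihydro-1-benzofuran-5-yl}methanol
Conditions: iBu2AlH, CH2Cl2, −78 °C; aq. potassium sodium tartrate
Reagents that add atoms: none
Why: Hydride reduction of the aryl ester to the benzylic alcohol, to which the silyl ether, the benzyl ether and the cis ring C are inert.

Step 10
Reactants: 14 benzylic alcohol
Product: 16 ethyl (E)-3-{(2S,3S)-2-[4-(benzyloxy)-3-methoxyphenyl]-7-methoxy-3-{[(triisopropylsilyl)oxy]methyl}-2,3-dihydro-1-benzofuran-5-yl}prop-2-enoate, via aldehyde 15 (not isolated)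
Conditions: MnO2, Ph3P=CHCO2Et, CH2Cl2, reflux
Reagents that add atoms: ethyl (triphenylphosphoranylidene)acetate CCOC(=O)C=P(c1ccccc1)(c1ccccc1)c1ccccc1
Why: Tandem oxidation–Wittig process, in which MnO2 oxidises the benzylic alcohol and the stabilised ylide traps the aldehyde as it forms to give the E enoate.

Step 11
Reactants: 16 enoate
Product: 17 (E)-3-{(2S,3S)-2-[4-(benzyloxy)-3-methoxyphenyl]-7-methoxy-3-{[(triisopropylsilyl)oxy]methyl}-2,3-dihydro-1-benzofuran-5-yl}prop-2-en-1-ol
Conditions: iBu2AlH, CH2Cl2, −78 °C; aq. potassium sodium tartrate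
Reagents that add atoms: none
Why: 1,2-Reduction of the enoate by iBu2AlH should give the E allylic alcohol without conjugate reduction.

Step 12
Reactants: 17 cinnamyl alcohol
Product: 18 (2S,3S)-2-[4-(benzyloxy)-3-methoxyphenyl]-5-[(E)-3-bromoprop-1-en-1-yl]-7-methoxy-3-{[(triisopropylsilyl)oxy]methyl}-2,3-dihydro-1-benzofuran
Conditions: CBr4, PPh3, CH2Cl2, −20 to 0 °C; used at once
Reagents that add atoms: tetrabromomethane BrC(Br)(Br)Br
Why: The Appel reaction converts the primary allylic alcohol into the bromide under nearly neutral conditions, so no acid is present that could epimerise C2.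

Step 13
Reactants: 19 syringaldehyde
Product: 20 4-(benzyloxy)-3,5-dimethoxybenzaldehyde
Conditions: BnBr, K2CO3, DMF, rt
Reagents that add atoms: benzyl bromide BrCc1ccccc1
Why: Williamson O-benzylation of the acidic phenol.

Step 14
Reactants: 20 4-(benzyloxy)-3,5-dimethoxybenzaldehyde
Product: 21 rac-1-[4-(benzyloxy)-3,5-dimethoxyphenyl]prop-2-en-1-ol
Conditions: CH2=CHMgBr, THF, 0 °C
Reagents that add atoms: vinylmagnesium bromide C=C[Mg]Br
Why: Grignard 1,2-addition to the aldehyde gives the racemic aryl vinyl carbinol for resolution.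

Step 15
Reactants: 21 racemic aryl vinyl carbinol
Product: 22 (R)-[4-(benzyloxy)-3,5-dimethoxyphenyl][(2S)-oxiran-2-yl]methanol (erythro)
Conditions: tBuOOH (0.45 equiv), Ti(OiPr)4 (cat.), D-(−)-diisopropyl tartrate (cat.), 4 Å MS, CH2Cl2, −20 °C
Reagents that add atoms: tert-butyl hydroperoxide CC(C)(C)OO
Why: Sharpless kinetic resolution, in which the D-(−)-tartrate catalyst should epoxidise the (S)-carbinol fast and on the face that gives the erythro epoxy alcohol while the (R)-carbinol is left, so the carbinol centre (future C1') is selected and the oxirane centre is set by the catalyst.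

Step 16
Reactants: 22 epoxy alcohol; 18 cinnamyl bromide
Product: 23 (2S,3S)-2-[4-(benzyloxy)-3-methoxyphenyl]-5-[(E)-3-{(R)-[4-(benzyloxy)-3,5-dimethoxyphenyl][(2S)-oxiran-2-yl]methoxy}prop-1-en-1-yl]-7-methoxy-3-{[(triisopropylsilyl)oxy]methyl}-2,3-dihydro-1-benzofuran
Conditions: NaH added last to 22 + 18, Bu4NI (cat.), THF–DMF, 0 °C to rt
Reagents that add atoms: none
Why: Williamson etherification by SN2 at the primary allylic bromide, which leaves the carbinol C–O bond and its configuration untouched, while trapping the alkoxide as it forms should hold back Payne rearrangement.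

Step 17
Reactants: 23 epoxy cinnamyl ether
Product: 25 (1'S,3a'R,4'S,6a'R)-furofuran bearing 4-(benzyloxy)-3,5-dimethoxyphenyl on C1' plus the (2S,3S) ring A/B/C unit (O-benzyl; O-silyl) on C4', via benzylic iodide 24 (not isolated)
Conditions: Cp2TiCl (from Cp2TiCl2, Zn, THF) added slowly to 23, THF, rt; then I2, rt to 50 °C
Reagents that add atoms: none
Why: Titanocene chloride epoxide opening, 5-exo-trig radical cyclisation and iodine-induced ether closure (known for epoxy cinnamyl ethers leading to furofuran lignans): trivalent titanium opens the oxirane to the secondary C6a' radical, which erases the oxirane centre; ring D closes at C6a'–C3a' through a chair-like transition state with ring F pseudo-equatorial (C1'/C6a' trans, C6a'/C3a' cis, both controlled by C1'); I2 then converts the benzylic titanium species into iodide 24, which the titanium alkoxide should displace on the convex face to close ring E and place ring B exo on C4'.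

Step 18
Reactants: 25 protected furofuran
Product: 26 primary alcohol with both phenols still O-benzylated
Conditions: Bu4NF, THF, 0 °C to rt
Reagents that add atoms: none
Why: Fluoride cleaves the Si–O bond while both phenols are still benzylated, so no phenoxide can open ring C through a quinone methide.

Step 19
Reactants: 26 bis(benzyl ether)
Product: 27 target, 4-[(1S,3aR,4S,6aR)-4-{(2S,3S)-2-(4-hydroxy-3-methoxyphenyl)-3-(hydroxymethyl)-7-methoxy-2,3-dihydro-1-benzofuran-5-yl}tetrahydro-1H,3H-furo[3,4-c]furan-1-yl]-2,6-dimethoxyphenol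
Conditions: H2 (1 atm), Pd/C, EtOAc, rt, stopped when debenzylation is complete
Reagents that add atoms: none
Why: Neutral hydrogenolysis of the two aryl benzyl ethers should be much faster than cleavage of the hindered secondary benzylic C–O bonds of rings C, D and E, and it touches no stereocentre.

## Compound list

1 | (R)-2,2-dimethyl-1,3-dioxolane-4-carbaldehyde | O=C[C@H]1COC(C)(C)O1 | starting material
2 | (S)-4-ethynyl-2,2-dimethyl-1,3-dioxolane | C#C[C@H]1COC(C)(C)O1 | intermediate
3 | (S)-but-3-yne-1,2-diol | O[C@@H](C#C)CO | intermediate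
4 | (S)-1-[(triisopropylsilyl)oxy]but-3-yn-2-ol | O[C@@H](C#C)CO[Si](C(C)C)(C(C)C)C(C)C | intermediate
5 | (S)-1-[(triisopropylsilyl)oxy]but-3-yn-2-yl methanesulfonate | CS(=O)(=O)O[C@@H](C#C)CO[Si](C(C)C)(C(C)C)C(C)C | intermediate
6 | (P)-tributyl{4-[(triisopropylsilyl)oxy]buta-1,2-dien-1-yl}stannane | [H]C(CO[Si](C(C)C)(C(C)C)C(C)C)=[C@]=C([H])[Sn](CCCC)(CCCC)CCCC | intermediate
7 | 4-(benzyloxy)-3-methoxybenzaldehyde | COc1cc(C=O)ccc1OCc1ccccc1 | starting material
8 | (1S,2S) syn homopropargylic alcohol | COc1cc([C@@H](O)[C@@H](C#C)CO[Si](C(C)C)(C(C)C)C(C)C)ccc1OCc1ccccc1 | intermediate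
9 | 3,6-dichloro-4-methoxypyridazine | COc1cc(Cl)nnc1Cl | starting material
10 | methyl 6-chloro-5-methoxypyridazine-3-carboxylate | COC(=O)c1cc(OC)c(Cl)nn1 | intermediate
11 | (1S,2S) pyridazinyl ether, precursor of the key step | COc1cc([C@@H](Oc2nnc(C(=O)OC)cc2OC)[C@@H](C#C)CO[Si](C(C)C)(C(C)C)C(C)C)ccc1OCc1ccccc1 | intermediate
12 | bridged 2,3-diazabicyclo[2.2.2]octa-2,5,7-triene adduct (bridgehead centres open, both forms give 13) | COC(=O)C12N=NC3(O[C@H](c4ccc(OCc5ccccc5)c(OC)c4)[C@H](CO[Si](C(C)C)(C(C)C)C(C)C)C3=C1)C(OC)=C2 | intermediate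
13 | (2S,3S) cis dihydrobenzofuran 5-methyl ester, product of the key step | COc1cc([C@H]2Oc3c(OC)cc(C(=O)OC)cc3[C@H]2CO[Si](C(C)C)(C(C)C)C(C)C)ccc1OCc1ccccc1 | intermediate
14 | (2S,3S) 5-hydroxymethyl compound | COc1cc([C@H]2Oc3c(OC)cc(CO)cc3[C@H]2CO[Si](C(C)C)(C(C)C)C(C)C)ccc1OCc1ccccc1 | intermediate
15 | (2S,3S) 5-carbaldehyde | COc1cc([C@H]2Oc3c(OC)cc(C=O)cc3[C@H]2CO[Si](C(C)C)(C(C)C)C(C)C)ccc1OCc1ccccc1 | intermediate
16 | (2S,3S) ethyl (E)-enoate | COc1cc([C@H]2Oc3c(OC)cc(/C=C/C(=O)OCC)cc3[C@H]2CO[Si](C(C)C)(C(C)C)C(C)C)ccc1OCc1ccccc1 | intermediate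
17 | (2S,3S) (E)-cinnamyl alcohol | COc1cc([C@H]2Oc3c(OC)cc(/C=C/CO)cc3[C@H]2CO[Si](C(C)C)(C(C)C)C(C)C)ccc1OCc1ccccc1 | intermediate
18 | (2S,3S) (E)-cinnamyl bromide | COc1cc([C@H]2Oc3c(OC)cc(/C=C/CBr)cc3[C@H]2CO[Si](C(C)C)(C(C)C)C(C)C)ccc1OCc1ccccc1 | intermediate
19 | syringaldehyde | COc1cc(C=O)cc(OC)c1O | starting material
20 | 4-(benzyloxy)-3,5-dimethoxybenzaldehyde | COc1cc(C=O)cc(OC)c1OCc1ccccc1 | intermediate
21 | rac-1-[4-(benzyloxy)-3,5-dimethoxyphenyl]prop-2-en-1-ol | C=CC(O)c1cc(OC)c(OCc2ccccc2)c(OC)c1 | intermediate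
22 | (R)-[4-(benzyloxy)-3,5-dimethoxyphenyl][(2S)-oxiran-2-yl]methanol | O[C@@H]([C@@H]1CO1)c1cc(OC)c(OCc2ccccc2)c(OC)c1 | intermediate
23 | epoxy cinnamyl ether | COc1cc([C@H]2Oc3c(OC)cc(/C=C/CO[C@@H]([C@@H]4CO4)c4cc(OC)c(OCc5ccccc5)c(OC)c4)cc3[C@H]2CO[Si](C(C)C)(C(C)C)C(C)C)ccc1OCc1ccccc1 | intermediate
24 | monocyclic benzylic iodide (drawn as the free alcohol, in the flask its oxygen carries Cp2TiCl; C–I centre open) | COc1cc([C@H]2Oc3c(OC)cc(C(I)[C@H]4CO[C@H](c5cc(OC)c(OCc6ccccc6)c(OC)c5)[C@H]4CO)cc3[C@H]2CO[Si](C(C)C)(C(C)C)C(C)C)ccc1OCc1ccccc1 | intermediate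
25 | fully protected furofuran | COc1cc([C@H]2Oc3c(OC)cc([C@H]4OC[C@H]5[C@@H]4CO[C@@H]5c4cc(OC)c(OCc5ccccc5)c(OC)c4)cc3[C@H]2CO[Si](C(C)C)(C(C)C)C(C)C)ccc1OCc1ccccc1 | intermediate
26 | bis(O-benzyl) primary alcohol | COc1cc([C@H]2Oc3c(OC)cc([C@H]4OC[C@H]5[C@@H]4CO[C@@H]5c4cc(OC)c(OCc5ccccc5)c(OC)c4)cc3[C@H]2CO)ccc1OCc1ccccc1 | intermediate
27 | CNP0126146.1 | COc1cc([C@H]2Oc3c(OC)cc([C@H]4OC[C@H]5[C@@H]4CO[C@@H]5c4cc(OC)c(O)c(OC)c4)cc3[C@H]2CO)ccc1O | target

## Step count and risks

Total step count: 19. Longest linear sequence: 15 steps (steps 1–5, 7–12, 16–19).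

**Step 8.**
- Risk: the two alkoxy donors may slow the cycloaddition so much that retro-ene elimination, oxygen-to-nitrogen migration of the benzylic group or ionisation at C2 overtakes it.
- Fallback: it gives up the cycloaddition and closes ring C on a ready-made ring B by carbenoid C–H insertion, which is known to be cis-selective. It sets out from 7 and comes back at 16.
- NaBH4 in MeOH reduces 7 to 4-(benzyloxy)-3-methoxybenzyl alcohol F1.
- A Mitsunobu reaction (PPh3, diisopropyl azodicarboxylate, THF) with commercial methyl 4-hydroxy-3-iodo-5-methoxybenzoate gives the iodoaryl benzyl ether F2.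
- Pd(PPh3)4-catalysed coupling of the iodide with ethyl diazoacetate (Et3N, Bu4NBr, MeCN) gives the aryldiazoacetate F3.
- Dirhodium tetrakis[N-phthaloyl-(S)-tert-leucinate], Rh2(S-PTTL)4, or its enantiomer, whichever serves the (2S,3R) series, is used in toluene at low temperature. It inserts the carbenoid into the benzylic ether C–H bond to give the cis diester F4.
- iBu2AlH at −78 °C reduces both esters to the diol F5.
- MnO2 with Ph3P=CHCO2Et oxidises only the benzylic alcohol, through the hydroxy aldehyde F6, to the hydroxy enoate F7.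
- iPr3SiCl and imidazole then give 16.

**Step 17.**
- Risk: the benzylic radical may be reduced and protonated before iodine is added, the iodide may eliminate instead of closing, or closure may be poorly face-selective at C4'.
- Fallback: it separates the C–C closure from the C–O closure. It sets out from 23 and comes back at 25.
- The same Cp2TiCl opening and 5-exo cyclisation is quenched with aqueous NaH2PO4 to isolate the (2S,3R,4R)-tetrahydrofuran alcohol F8.
- A hypoiodite reaction (PhI(OAc)2, I2, visible light, cyclohexane–CH2Cl2) then generates the alkoxy radical. Its 1,5-hydrogen transfer is directed by geometry to the ring-B benzylic CH2, and oxidation with C–O closure gives 25.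

**Step 5.**
- Risk: simple diastereoselection in the open transition state may be poor with an aromatic aldehyde, while transfer of chirality from the allene stays intact.
- Fallback: it replaces substrate-controlled addition by reagent-controlled ketone reduction. It sets out from 8 obtained in admixture with its C1 epimer, the (1R,2S) anti alcohol F9, and comes back at 8. Both alcohols carry the same 2S centre.
- Dess–Martin periodinane (NaHCO3, CH2Cl2) therefore merges them into the single aryl ketone F10 under non-basic conditions.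
- Corey–Bakshi–Shibata reduction with the (R)-methyl oxazaborolidine and catecholborane (toluene, −78 °C), with the aryl group as the larger flank, should return the 1S alcohol 8 without hydroborating the alkyne.

## Further compounds

F1 | step 8 | 4-(benzyloxy)-3-methoxybenzyl alcohol | COc1cc(CO)ccc1OCc1ccccc1
F2 | step 8 | methyl 4-{[4-(benzyloxy)-3-methoxybenzyl]oxy}-3-iodo-5-methoxybenzoate | COC(=O)c1cc(I)c(OCc2ccc(OCc3ccccc3)c(OC)c2)c(OC)c1
F3 | step 8 | methyl 4-{[4-(benzyloxy)-3-methoxybenzyl]oxy}-3-(1-diazo-2-ethoxy-2-oxoethyl)-5-methoxybenzoate | CCOC(=O)C(=[N+]=[N-])c1cc(C(=O)OC)cc(OC)c1OCc1ccc(OCc2ccccc2)c(OC)c1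
F4 | step 8 | 3-ethyl 5-methyl (2S,3R)-cis-2-[4-(benzyloxy)-3-methoxyphenyl]-7-methoxy-2,3-dihydro-1-benzofuran-3,5-dicarboxylate | COc1cc([C@H]2Oc3c(OC)cc(C(=O)OC)cc3[C@H]2C(=O)OCC)ccc1OCc1ccccc1
F5 | step 8 | (2S,3S)-cis 3,5-bis(hydroxymethyl) compound | COc1cc([C@H]2Oc3c(OC)cc(CO)cc3[C@H]2CO)ccc1OCc1ccccc1
F6 | step 8 | (2S,3S)-cis 3-hydroxymethyl 5-carbaldehyde | COc1cc([C@H]2Oc3c(OC)cc(C=O)cc3[C@H]2CO)ccc1OCc1ccccc1
F7 | step 8 | (2S,3S)-cis 3-hydroxymethyl ethyl (E)-enoate | COc1cc([C@H]2Oc3c(OC)cc(/C=C/C(=O)OCC)cc3[C@H]2CO)ccc1OCc1ccccc1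
F8 | step 17 | (2S,3R,4R)-2-aryl-3-(hydroxymethyl)-4-(ring-B-methyl)tetrahydrofuran | COc1cc([C@H]2Oc3c(OC)cc(C[C@H]4CO[C@H](c5cc(OC)c(OCc6ccccc6)c(OC)c5)[C@H]4CO)cc3[C@H]2CO[Si](C(C)C)(C(C)C)C(C)C)ccc1OCc1ccccc1
F9 | step 5 | (1R,2S) anti homopropargylic alcohol | COc1cc([C@H](O)[C@@H](C#C)CO[Si](C(C)C)(C(C)C)C(C)C)ccc1OCc1ccccc1
F10 | step 5 | (S)-1-[4-(benzyloxy)-3-methoxyphenyl]-2-{[(triisopropylsilyl)oxy]methyl}but-3-yn-1-one | COc1cc(C(=O)[C@@H](C#C)CO[Si](C(C)C)(C(C)C)C(C)C)ccc1OCc1ccccc1
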